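## Retrosynthetic overview

1. Lobophynin B ⇐ site-selective saturation of C13=C14 in a 13,14-dehydro bicycle (cembrane numbering).
2. That bicycle ⇐ one tandem ene–yne–ene ring-closing metathesis of an acyclic dienyne: C1=C15 (2,5-dihydrofuran) and C13=C14 (14-membered carbocycle) close in the same operation; C1 and C14 are the two carbons of an ethynyl group on C2.
3. Dienyne ⇐ Wittig methylenation of an ω-enal; (7R,8R)-oxirane by Shi epoxidation of the only electron-rich alkene; ω-enal by SeO2 oxidation of the farnesyl terminus.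
4. C15–C17 and the ring oxygen ⇐ O-alkylation of the C2 carbinol with 3-chloro-2-(chloromethyl)prop-1-ene, then acetate; C2 ⇐ catalytic asymmetric alkynylation of (2E,6E)-farnesal.
5. Ring order: oxirane first (acyclic stage), then the dihydrofuran and the macrocycle together.

Assumption: (S,S)-ProPhenol/Me2Zn is taken to give the 3R carbinol in step 2; if the sense is the opposite, (R,R)-ProPhenol is used and nothing else changes.

## Route

Step 1
Reactants: 1 (2E,6E)-farnesol
Product: 2 (2E,6E)-farnesal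
Conditions: MnO2 (activated, excess), CH2Cl2, rt
Reagents that add atoms: none
Why: MnO2 oxidation of a primary allylic alcohol stops at the enal and does not isomerise the 2E double bond; no stereocenter is formed.

Step 2
Reactants: 2 (2E,6E)-farnesal; 3 trimethylsilylacetylene
Product: 5 (3R,4E,8E)-5,9,13-trimethyltetradeca-4,8,12-trien-1-yn-3-ol, via silyl alkynol 4 (not isolated)
Conditions: (S,S)-ProPhenol (10 mol%), Me2Zn, Ph3P=O (20 mol%), toluene, 4 °C; aq NH4Cl; then K2CO3, MeOH, rt
Reagents that add atoms: trimethylsilylacetylene, C#C[Si](C)(C)C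
Why: Trost dinuclear-zinc ProPhenol asymmetric alkynylation of an enal sets the carbinol centre (C2 of the target, 3R here) by catalyst control, and K2CO3/MeOH then cleaves only the C–Si bond to free the terminal alkyne.

Step 3
Reactants: 5 (3R,4E,8E)-5,9,13-trimethyltetradeca-4,8,12-trien-1-yn-3-ol; 6 3-chloro-2-(chloromethyl)prop-1-ene; 7 potassium acetate
Product: 9 2-({[(3R,4E,8E)-5,9,13-trimethyltetradeca-4,8,12-trien-1-yn-3-yl]oxy}methyl)prop-2-en-1-yl acetate, via chloro ether 8 (not isolated)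
Conditions: NaH (1.05 equiv), THF–DMF, 0 °C; 6 (5 equiv), Bu4NI (cat.), 0 °C to rt; then KOAc (excess), 60 °C, same flask
Reagents that add atoms: 3-chloro-2-(chloromethyl)prop-1-ene, C=C(CCl)CCl; potassium acetate, CC(=O)[O-].[K+]
Why: Williamson etherification with the symmetrical bis-allylic chloride (SN2 and SN2' give the same ether), then SN2 displacement of the remaining allylic chloride by acetate, installs C15–C17; only the O–H bond of the carbinol is broken, so 3R is retained.

Step 4
Reactants: 9 2-({[(3R,4E,8E)-5,9,13-trimethyltetradeca-4,8,12-trien-1-yn-3-yl]oxy}methyl)prop-2-en-1-yl acetate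
Product: 11 2-({[(3R,4E,8E,12E)-5,9,13-trimethyl-14-oxotetradeca-4,8,12-trien-1-yn-3-yl]oxy}methyl)prop-2-en-1-yl acetate, via allylic alcohol 10 (not isolated)
Conditions: SeO2 (cat.), salicylic acid (cat.), t-BuOOH, CH2Cl2, rt; then MnO2, CH2Cl2, rt on the crude alcohol/aldehyde mixture
Reagents that add atoms: selenium dioxide, O=[Se]=O; tert-butyl hydroperoxide, CC(C)(C)OO
Why: Sharpless SeO2/t-BuOOH allylic oxidation (ene reaction, then [2,3]-sigmatropic shift) attacks the E-methyl of the terminal, most electron-rich trisubstituted alkene, and MnO2 converges the mixture on the (E)-enal; no stereocenter is touched.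

Step 5
Reactants: 11 2-({[(3R,4E,8E,12E)-5,9,13-trimethyl-14-oxotetradeca-4,8,12-trien-1-yn-3-yl]oxy}methyl)prop-2-en-1-yl acetate
Product: 12 2-({[(3R,4E,8R,9R,12E)-8,9-epoxy-5,9,13-trimethyl-14-oxotetradeca-4,12-dien-1-yn-3-yl]oxy}methyl)prop-2-en-1-yl acetate
Conditions: D-fructose-derived Shi ketone (30 mol%), KHSO5 (Oxone, 2KHSO5·KHSO4·K2SO4, 1.4 equiv), K2CO3, Bu4NHSO4 (cat.), MeCN–dimethoxymethane–aq Na2B4O7 buffer, 0 °C
Reagents that add atoms: potassium peroxymonosulfate, [K+].[O-]S(=O)(=O)OO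
Why: In this Shi asymmetric epoxidation the 8,9-alkene is the only electron-rich one (4,5 is deactivated by the allylic/propargylic ether, 12,13 by the aldehyde, the 1,1-disubstituted one by two allylic oxygens), and the D-fructose ketone gives the (R,R)-oxirane from an E-trisubstituted alkene through the spiro transition state, setting C7 and C8 of the target.

Step 6
Reactants: 12 2-({[(3R,4E,8R,9R,12E)-8,9-epoxy-5,9,13-trimethyl-14-oxotetradeca-4,12-dien-1-yn-3-yl]oxy}methyl)prop-2-en-1-yl acetate; 13 methyltriphenylphosphonium bromide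
Product: 14 2-({[(3R,4E,8R,9R,12E)-8,9-epoxy-5,9,13-trimethylpentadeca-4,12,14-trien-1-yn-3-yl]oxy}methyl)prop-2-en-1-yl acetate
Conditions: KN(SiMe3)2, THF, −78 °C to 0 °C (ylide 1.2 equiv)
Reagents that add atoms: methyltriphenylphosphonium bromide, C[P+](c1ccccc1)(c1ccccc1)c1ccccc1.[Br-]
Why: Wittig methylenation of the aldehyde with the non-stabilised ylide at low temperature is much faster than attack on the acetate and gives the terminal 1,3-diene; the epoxide and the stereocenters are not affected.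

Step 7
Reactants: 14 2-({[(3R,4E,8R,9R,12E)-8,9-epoxy-5,9,13-trimethylpentadeca-4,12,14-trien-1-yn-3-yl]oxy}methyl)prop-2-en-1-yl acetate
Product: 15 (2R,7R,8R,3E,11E)-17-acetoxy-2,16:7,8-diepoxycembra-1(15),3,11,13-tetraene (13E/13Z mixture)
Conditions: second-generation Hoveyda–Grubbs catalyst RuCl2(H2IMes)(=CH-C6H4-2-OiPr) (15 mol%, in portions), 1,4-benzoquinone (10 mol%), toluene (1 mM, slow addition), 80 °C, Ar sparge
Reagents that add atoms: none
Why: Tandem ene–yne–ene ring-closing metathesis (dienyne RCM): Ru loads at the diene terminus and adds to the unsubstituted alkyne carbon (the endo mode usual for macrocyclic enyne RCM), closing the 14-membered ring and leaving a carbene on C1 that closes the five-membered ring onto the 1,1-disubstituted alkene with loss of ethene; the reverse order (five-membered ring first, then macrocycle through the C14 carbene) gives the same product, no stereocenter is touched, and the C13=C14 geometry does not matter because that bond is saturated next.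

Step 8
Reactants: 15 (2R,7R,8R,3E,11E)-17-acetoxy-2,16:7,8-diepoxycembra-1(15),3,11,13-tetraene
Product: 16 lobophynin B, (2R,7R,8R,3E,11E)-17-acetoxy-2,16:7,8-diepoxycembra-1(15),3,11-triene
Conditions: 2-nitrobenzenesulfonylhydrazide (about 4 equiv, monitored), Et3N, CH2Cl2, rt
Reagents that add atoms: none
Why: Diimide reduction (concerted syn transfer of H2) is about ten times or more faster for a 1,2-disubstituted alkene than for tri- and tetrasubstituted ones, so only C13=C14 is saturated, and the neutral conditions leave the epoxide, the allylic acetate and the doubly allylic ether centre C2 intact.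

## Compound list

1 | (2E,6E)-farnesol | CC(C)=CCC/C(C)=C/CC/C(C)=C/CO | starting material
2 | (2E,6E)-farnesal | CC(C)=CCC/C(C)=C/CC/C(C)=C/C=O | intermediate
3 | trimethylsilylacetylene | C#C[Si](C)(C)C | starting material
4 | (3R,4E,8E)-5,9,13-trimethyl-1-(trimethylsilyl)tetradeca-4,8,12-trien-1-yn-3-ol | C[Si](C)(C)C#C[C@H](O)/C=C(C)/CC/C=C(C)/CCC=C(C)C | intermediate
5 | (3R,4E,8E)-5,9,13-trimethyltetradeca-4,8,12-trien-1-yn-3-ol | C#C[C@H](O)/C=C(C)/CC/C=C(C)/CCC=C(C)C | intermediate
6 | 3-chloro-2-(chloromethyl)prop-1-ene | C=C(CCl)CCl | starting material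
7 | potassium acetate | CC(=O)[O-].[K+] | starting material
8 | (3R,4E,8E)-3-{[2-(chloromethyl)prop-2-en-1-yl]oxy}-5,9,13-trimethyltetradeca-4,8,12-trien-1-yne | C#C[C@H](OCC(=C)CCl)/C=C(C)/CC/C=C(C)/CCC=C(C)C | intermediate
9 | 2-({[(3R,4E,8E)-5,9,13-trimethyltetradeca-4,8,12-trien-1-yn-3-yl]oxy}methyl)prop-2-en-1-yl acetate | C#C[C@H](OCC(=C)COC(C)=O)/C=C(C)/CC/C=C(C)/CCC=C(C)C | intermediate
10 | 2-({[(3R,4E,8E,12E)-14-hydroxy-5,9,13-trimethyltetradeca-4,8,12-trien-1-yn-3-yl]oxy}methyl)prop-2-en-1-yl acetate | C#C[C@H](OCC(=C)COC(C)=O)/C=C(C)/CC/C=C(C)/CC/C=C(C)/CO | intermediate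
11 | 2-({[(3R,4E,8E,12E)-5,9,13-trimethyl-14-oxotetradeca-4,8,12-trien-1-yn-3-yl]oxy}methyl)prop-2-en-1-yl acetate | C#C[C@H](OCC(=C)COC(C)=O)/C=C(C)/CC/C=C(C)/CC/C=C(C)/C=O | intermediate
12 | 2-({[(3R,4E,8R,9R,12E)-8,9-epoxy-5,9,13-trimethyl-14-oxotetradeca-4,12-dien-1-yn-3-yl]oxy}methyl)prop-2-en-1-yl acetate | C#C[C@H](OCC(=C)COC(C)=O)/C=C(C)/CC[C@H]1O[C@]1(C)CC/C=C(C)/C=O | intermediate
13 | methyltriphenylphosphonium bromide | C[P+](c1ccccc1)(c1ccccc1)c1ccccc1.[Br-] | starting material
14 | 2-({[(3R,4E,8R,9R,12E)-8,9-epoxy-5,9,13-trimethylpentadeca-4,12,14-trien-1-yn-3-yl]oxy}methyl)prop-2-en-1-yl acetate | C#C[C@H](OCC(=C)COC(C)=O)/C=C(C)/CC[C@H]1O[C@]1(C)CC/C=C(C)/C=C | intermediate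
15 | (2R,7R,8R,3E,11E)-17-acetoxy-2,16:7,8-diepoxycembra-1(15),3,11,13-tetraene (13E/13Z mixture, C13=C14 geometry left open in the SMILES) | CC(=O)OCC1=C2C=C/C(C)=C/CC[C@@]3(C)O[C@@H]3CC/C(C)=C/[C@H]2OC1 | intermediate
16 | lobophynin B, (2R,7R,8R,3E,11E)-17-acetoxy-2,16:7,8-diepoxycembra-1(15),3,11-triene | CC(=O)OCC1=C2CC/C(C)=C/CC[C@@]3(C)O[C@@H]3CC/C(C)=C/[C@H]2OC1 | target

## Step count and risks

Total step count: 8 (steps 2, 3 and 4 are two-stage operations run without isolating 4, 8 and 10).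
Longest linear sequence: 8 steps, from 1.

Steps most likely to fail:

Step 7, the tandem ring closure. The Ru carbene on C1 is hindered and must form a tetrasubstituted alkene; the wrong metathesis modes (13-membered ring by exo attack, six-membered ring by endo attack) and oligomerisation compete. This exact ring-size combination is untested. Fallback: separate the two ring closures. Setting out from 14, enyne ring-closing metathesis under an ethene atmosphere (second-generation Grubbs catalyst RuCl2(H2IMes)(PCy3)(=CHPh), CH2Cl2, 40 °C) closes only the five-membered ring. This gives the monocyclic triene [(5R)-4-ethenyl-5-{(1E)-2-methyl-4-[(2R,3R)-3-methyl-3-[(3E)-4-methylhexa-3,5-dien-1-yl]oxiran-2-yl]but-1-en-1-yl}-2,5-dihydrofuran-3-yl]methyl acetate F1, which is isolated. A separate macrocyclic diene–diene ring-closing metathesis of its two vinyl groups at high dilution (toluene, 80 °C, Ar sparge) then closes the 14-membered ring, and the route is rejoined at 15.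

Step 5, the Shi epoxidation. KHSO5 at pH 10.5 may oxidise the free enal (to the acid or by nucleophilic epoxidation), and selectivity against the 4,5-alkene rests on deactivation by an ether oxygen only. Fallback: keep the ω-terminus at the alcohol level during epoxidation. Setting out from 10 (isolated after the SeO2 stage instead of being oxidised), TBSCl/imidazole gives 2-({[(3R,4E,8E,12E)-14-{[tert-butyl(dimethyl)silyl]oxy}-5,9,13-trimethyltetradeca-4,8,12-trien-1-yn-3-yl]oxy}methyl)prop-2-en-1-yl acetate F2. Shi epoxidation under the step 5 conditions then gives 2-({[(3R,4E,8R,9R,12E)-14-{[tert-butyl(dimethyl)silyl]oxy}-8,9-epoxy-5,9,13-trimethyltetradeca-4,12-dien-1-yn-3-yl]oxy}methyl)prop-2-en-1-yl acetate F3. Bu4NF buffered with AcOH removes the silyl group to give 2-({[(3R,4E,8R,9R,12E)-8,9-epoxy-14-hydroxy-5,9,13-trimethyltetradeca-4,12-dien-1-yn-3-yl]oxy}methyl)prop-2-en-1-yl acetate F4, and MnO2 oxidation brings the route back at 12.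

Step 2, the asymmetric alkynylation. A β,β-disubstituted enal may give lower enantioselectivity than the reported enals, and the sense of induction rests on the assumption above. Fallback: set C2 by reduction instead of addition. Setting out from 2, lithium trimethylsilylacetylide (from 3 and n-BuLi, THF, −78 °C) gives racemic (4E,8E)-5,9,13-trimethyl-1-(trimethylsilyl)tetradeca-4,8,12-trien-1-yn-3-ol F5. MnO2 gives the ynone (4E,8E)-5,9,13-trimethyl-1-(trimethylsilyl)tetradeca-4,8,12-trien-1-yn-3-one F6. Corey–Bakshi–Shibata reduction with the (R)-methyl oxazaborolidine and catecholborane at −78 °C (alkynyl as the small group) gives the 3R alcohol, and the route is rejoined at 4, which is desilylated to 5 as in step 2.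

## Further compounds

F1 | step 7 | [(5R)-4-ethenyl-5-{(1E)-2-methyl-4-[(2R,3R)-3-methyl-3-[(3E)-4-methylhexa-3,5-dien-1-yl]oxiran-2-yl]but-1-en-1-yl}-2,5-dihydrofuran-3-yl]methyl acetate | C=CC1=C(COC(C)=O)CO[C@@H]1/C=C(C)/CC[C@H]2O[C@]2(C)CC/C=C(C)/C=C
F2 | step 5 | 2-({[(3R,4E,8E,12E)-14-{[tert-butyl(dimethyl)silyl]oxy}-5,9,13-trimethyltetradeca-4,8,12-trien-1-yn-3-yl]oxy}methyl)prop-2-en-1-yl acetate | C#C[C@H](OCC(=C)COC(C)=O)/C=C(C)/CC/C=C(C)/CC/C=C(C)/CO[Si](C)(C)C(C)(C)C
F3 | step 5 | 2-({[(3R,4E,8R,9R,12E)-14-{[tert-butyl(dimethyl)silyl]oxy}-8,9-epoxy-5,9,13-trimethyltetradeca-4,12-dien-1-yn-3-yl]oxy}methyl)prop-2-en-1-yl acetate | C#C[C@H](OCC(=C)COC(C)=O)/C=C(C)/CC[C@H]1O[C@]1(C)CC/C=C(C)/CO[Si](C)(C)C(C)(C)C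
F4 | step 5 | 2-({[(3R,4E,8R,9R,12E)-8,9-epoxy-14-hydroxy-5,9,13-trimethyltetradeca-4,12-dien-1-yn-3-yl]oxy}methyl)prop-2-en-1-yl acetate | C#C[C@H](OCC(=C)COC(C)=O)/C=C(C)/CC[C@H]1O[C@]1(C)CC/C=C(C)/CO
F5 | step 2 | racemic (4E,8E)-5,9,13-trimethyl-1-(trimethylsilyl)tetradeca-4,8,12-trien-1-yn-3-ol | C[Si](C)(C)C#CC(O)/C=C(C)/CC/C=C(C)/CCC=C(C)C
F6 | step 2 | (4E,8E)-5,9,13-trimethyl-1-(trimethylsilyl)tetradeca-4,8,12-trien-1-yn-3-one | C[Si](C)(C)C#CC(=O)/C=C(C)/CC/C=C(C)/CCC=C(C)C
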